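**Analysis of the target**

The target is an open-chain tetramer of phloroglucinol-type units: four benzene rings joined only by three diaryl ether bonds and carrying ten free phenolic hydroxyls. With the rings lettered A to D in the order of the SMILES string, ring A is a 2,4,6-trihydroxyphenoxy group and ring B is a 3,5-dihydroxybenzene that carries the oxygen to ring A on B1 and the oxygen to ring C on the neighbouring B6. Ring C is a 3,5-dihydroxyphenylene bonded through C1 to ring B and through C4 to ring D, and ring D is a 3,4,5-trihydroxyphenyl (pyrogallol) group. There is no stereocentre and no stable axial chirality, so the task is one of regiochemistry and ether construction only. The free decaphenol is sensitive to air and base, so every hydroxyl is best kept masked until the last step. The difficulty lies in forming three ether bonds between electron-rich rings that carry no activating group, each at a carbon flanked by two oxygen substituents on at least one side. The second difficulty is placing two different aryloxy groups on adjacent carbons of the 1,2,3,5-tetraoxygenated ring B without ambiguity. The route rests on the sequence B1 (aryloxy), B6 (aryloxy), B5 (oxygen): this is what a 3,5-dimethoxybenzyne with its triple bond between B1 and B6 gives when a nucleophile adds at B1 and an electrophile at B6.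

**Retrosynthetic reasoning**

The last disconnection is the ten O–CH3 bonds of 20. Carrying all hydroxyls as methyl ethers keeps the rings inert to base, copper, organolithium reagents and air. Decamethyl ether 19 must then lose only alkyl–oxygen bonds in one Lewis-acid dealkylation, leaving the three aryl–O–aryl links intact.

In 19 the bond between the B6 carbon and the ether oxygen to ring C is cut, giving aryl iodide 13 and phenol 18. This is the most congested carbon of ring B, and it is exactly where the aryne chemistry leaves a halogen. Phenol 18 has no ortho substituent at C1, so the steric burden of a copper-catalysed O-arylation sits on the iodide alone. Cutting the A–B ether at this stage instead would require a doubly ortho-substituted phenol to meet a doubly ortho-substituted halide.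

Iodide 13 is opened at two bonds at once, B1–O and B6–I. This leads back to silyl triflate 8 as the source of aryne 11, to phenol 9 as its potassium salt 10, and to an iodine donor. The gain is that both neighbouring substituents of ring B are introduced in one operation, with their relative positions fixed by the aryne and not by a selective halogenation. The forward reaction must achieve O-arylation of the phenoxide, attack at B1 and not B6, and iodination of the aryl anion before it is protonated.

Triflate 8 is traced to 3,5-dimethoxyphenol 1. The phenol oxygen becomes the triflate. The silyl group is placed on the carbon between that oxygen and a methoxy group by directed ortho-metalation of carbamate 2, giving silyl carbamate 6. The two ortho positions of 2 are equivalent, so only the competition with the position between the two methoxy groups has to be won.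

Phenol 18 is cut at the C4–O bond to ring D and its C1 hydroxyl is traced to a formyl group. Aldehyde 16 comes from bromide 14 and phenol 15 by a copper-catalysed etherification, in which the formyl group activates the bromide. A Baeyer–Villiger oxidation then turns the formyl carbon into the C1 oxygen. Ring A (9), ring C (14) and ring D (15) are thus bought with their oxygen patterns complete.

**Alternatives that were turned down**

Alternative 1: Ring A is not bought but built. It is disconnected at two C–C bonds, so that the dianion of dimethyl 3-oxopentanedioate A2 is acylated twice by aryloxymalonate A3, which already carries rings B, C and D. The product is the trihydroxyisophthalate A1; ester hydrolysis, decarboxylation and demethylation would follow. In its favour, the A–O–B bond arises from an alkylation at a malonate carbon, which is sterically undemanding and classical; on that single bond it is stronger than the chosen route. Against it, A3 has an acidic methine that the dianion of A2 will deprotonate before it attacks an ester, and the resulting malonate enolate is a poor acyl donor. Two extra ester groups must then be removed from an electron-rich ring. Above all, A3 has to be made from phenol A4, in which the hindered B6–O–C1 ether and a differentiated B1 hydroxyl are already in place, so the ring B problem remains unsolved and the sequence is longer. The chosen route uses ring A as a commercial phenol and settles the ring B pattern in the same step that attaches it.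

Alternative 2: This concerns the C–D ether only. Ring C is introduced as quinone diazide A6. Rh2(OAc)4 converts it into a carbenoid that inserts into the O–H bond of phenol 15 and aromatises to phenol A5, which has the same structure as 18. In its favour, the bond to the carbon flanked by two methoxy groups forms at ambient temperature under neutral conditions, and the C1 hydroxyl is released directly, with no oxidation step; in mildness it is superior to the copper coupling and Baeyer–Villiger pair used here. Against it, A6 needs nitrogen introduction para to a phenol, reduction and diazotisation, and is an energetic compound. The electron-rich ring of 15 also offers the carbenoid competing C–H insertion and ring-addition pathways. The alternative gives no answer for ring B and does not shorten the overall sequence, since 18 is reached here in two steps from commercial materials. It could replace steps 5 and 6 but does not replace the aryne step.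

Alternative 3: The B6–O bond is made by addition–elimination. The phenoxide of 18 displaces fluoride from fluoroaldehyde A7, in which a formyl group para to B6 activates the ring and later becomes the B3 hydroxyl by Baeyer–Villiger oxidation; the product of the key step is aldehyde A8. In its favour, the hardest bond of the target is formed by a well-understood, metal-free reaction with a small leaving group, and the formyl group is fully used. For the certainty of the B–C bond it is stronger than the chosen route, which relies on an untested three-component coupling followed by a copper coupling at a doubly flanked iodide. Against it, A7 must carry ring A on a carbon meta to the formyl group, where addition–elimination is not possible. Phenol 9 would have to be attached by copper catalysis to a ring whose activated fluoride the same phenoxide would attack first, or ring A would have to be built up in further steps. The fluoride of A7 is also flanked by two donor oxygens, which slows the displacement. The chosen route instead offers a short convergent sequence in which one step installs both ortho substituents of ring B with regiocontrol from the aryne, with no carbon introduced that must later be excised.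

Key step: step 4

Assumption: 2,4,6-trimethoxyphenol 9, 4-bromo-3,5-dimethoxybenzaldehyde 14 and 3,4,5-trimethoxyphenol 15 are taken as catalogue compounds, and methyl ethers serve as the only protecting groups.

Step 1
Reactants: 1 3,5-dimethoxyphenol
Product: 2 3,5-dimethoxyphenyl N-(propan-2-yl)carbamate
Conditions: i-PrNCO, Et3N (cat.), CH2Cl2, rt
Reagents that add atoms: isopropyl isocyanate, CC(C)N=C=O
Why: Base-catalysed addition of the phenol O–H to the isocyanate (carbamoylation) should be clean; the secondary carbamate is chosen because after N-silylation it is a strong ortho-directing group and it can later be removed under mild amine conditions.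

Step 2
Reactants: 2 3,5-dimethoxyphenyl N-(propan-2-yl)carbamate
Product: 6 3,5-dimethoxy-2-(trimethylsilyl)phenyl N-(propan-2-yl)carbamate, via N-silyl carbamate 3 (not isolated), via aryllithium 4 (not isolated), via bis-silyl carbamate 5 (not isolated)
Conditions: TBSOTf, TMEDA, Et2O, 0 °C to rt; n-BuLi, TMEDA, −78 °C; TMSCl, −78 °C to rt; sat. aq NH4Cl
Reagents that add atoms: chlorotrimethylsilane, C[Si](C)(C)Cl; tert-butyldimethylsilyl trifluoromethanesulfonate, CC(C)(C)[Si](C)(C)OS(=O)(=O)C(F)(F)F (its silyl group is carried only by 3, 4 and 5); n-butyllithium, [Li]CCCC (lithium only in 4)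
Why: Directed ortho-metalation: in situ N-silylation makes the carbamate behave as a tertiary carbamate, and lithiation should occur at C2 (equivalent to C6), where carbamate and methoxy cooperate, in preference to C4 between the two weaker methoxy directors. Silylation at −78 °C pre-empts the anionic Fries shift, and the near-neutral work-up removes the labile N-silyl group without protodesilylating the electron-rich aryl silane.

Step 3
Reactants: 6 3,5-dimethoxy-2-(trimethylsilyl)phenyl N-(propan-2-yl)carbamate
Product: 8 3,5-dimethoxy-2-(trimethylsilyl)phenyl trifluoromethanesulfonate, via silylphenol 7 (not isolated)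
Conditions: DBU, Et2NH, MeCN, 40 °C; then PhNTf2, rt
Reagents that add atoms: N-phenylbis(trifluoromethanesulfonimide), O=S(=O)(N(c1ccccc1)S(=O)(=O)C(F)(F)F)C(F)(F)F
Why: One-pot carbamate cleavage and triflation: DBU deprotonates the N–H carbamate, which fragments (E1cB) to the phenoxide of 7 and isopropyl isocyanate, the latter being trapped by diethylamine as a urea. The phenoxide is then sulfonylated by the mild triflyl donor under conditions that leave the C–Si bond alone.

Step 4
Reactants: 8 3,5-dimethoxy-2-(trimethylsilyl)phenyl trifluoromethanesulfonate; 9 2,4,6-trimethoxyphenol
Product: 13 2-iodo-1,5-dimethoxy-3-(2,4,6-trimethoxyphenoxy)benzene, via potassium 2,4,6-trimethoxyphenoxide 10 (not isolated), via 3,5-dimethoxybenzyne 11 (not isolated), via arylpotassium 12 (not isolated)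
Conditions: 9, KH (1.0 equiv to 9), THF, 0 °C; then 18-crown-6, KF, C6F13I (2 equiv), 8 added slowly, THF, 0 °C to rt, dark, argon
Reagents that add atoms: perfluorohexyl iodide (tridecafluoro-1-iodohexane), FC(F)(F)C(F)(F)C(F)(F)C(F)(F)C(F)(F)C(F)(F)I; KH, [K+].[H-] (potassium only in 10 and 12)
Why: Proposed new method: fluoride attacks silicon of 8 and the resulting aryl anion expels triflate to give aryne 11, phenoxide 10 adds through oxygen at B1 to give arylpotassium 12, and 12 attacks the iodine atom of perfluorohexyl iodide (halophilic substitution) to form the B6–I bond while the perfluorohexyl anion collapses to perfluorohex-1-ene and fluoride, so that fluoride is regenerated. The closest known reaction types are three-component aryne couplings in which an amine or a thiolate adds and the aryl anion is capped by an iodine donor or by carbon dioxide, together with the two-component O-arylation of phenols by arynes; pairing a phenoxide with an iodine electrophile is the untested element. No ring is closed and no stereocentre is formed. Three selectivities are needed. O- over C-arylation is secured because both ortho carbons and the para carbon of 10 carry methoxy groups. Attack at B1 and not at B6 is secured by the B5 methoxy group next to the triple bond, which distorts the aryne so that the remote carbon is the more electrophilic and places the developing negative charge on the carbon flanked by two inductively withdrawing oxygens. Iodination over protonation of 12 is secured by preforming 10 with KH so that no O–H is present, by THF in place of acetonitrile, and by an excess of the iodine donor, with slow addition of 8 keeping the aryne concentration low so that 12 is not consumed by a second aryne. Light is excluded to suppress electron transfer from the electron-rich phenoxide to the perfluoroalkyl iodide.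

Step 5
Reactants: 14 4-bromo-3,5-dimethoxybenzaldehyde; 15 3,4,5-trimethoxyphenol
Product: 16 3,5-dimethoxy-4-(3,4,5-trimethoxyphenoxy)benzaldehyde
Conditions: CuI (10 mol %), picolinic acid (20 mol %), K3PO4, DMSO, 90 °C
Reagents that add atoms: none
Why: Ullmann-type diaryl ether synthesis with a ligand system suited to ortho-substituted partners; the bromide is activated by the para formyl group, phenol 15 is unhindered and electron-rich, and the aldehyde has no α-hydrogen to enolise under K3PO4.

Step 6
Reactants: 16 3,5-dimethoxy-4-(3,4,5-trimethoxyphenoxy)benzaldehyde
Product: 18 3,5-dimethoxy-4-(3,4,5-trimethoxyphenoxy)phenol, via aryl formate 17 (not isolated)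
Conditions: mCPBA, CH2Cl2, 0 °C to rt; then K2CO3, MeOH, rt, argon
Reagents that add atoms: mCPBA (3-chloroperoxybenzoic acid), OOC(=O)c1cccc(Cl)c1
Why: Baeyer–Villiger oxidation: in the Criegee adduct the aryl group, made electron-rich by the para aryloxy oxygen, should migrate in preference to hydride, as in the conversion of 3,4,5-trimethoxybenzaldehyde into its phenol. Mild methanolysis of formate 17 then frees the C1 hydroxyl without touching the ethers.

Step 7
Reactants: 13 2-iodo-1,5-dimethoxy-3-(2,4,6-trimethoxyphenoxy)benzene; 18 3,5-dimethoxy-4-(3,4,5-trimethoxyphenoxy)phenol
Product: 19 1,5-dimethoxy-2-[3,5-dimethoxy-4-(3,4,5-trimethoxyphenoxy)phenoxy]-3-(2,4,6-trimethoxyphenoxy)benzene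
Conditions: CuI (20 mol %), picolinic acid (40 mol %), K3PO4, DMSO, 100 °C, argon
Reagents that add atoms: none
Why: Copper-catalysed Ullmann-type O-arylation: phenol 18 has no ortho substituent, so the steric demand lies on the iodide only, and iodide is the halide most readily engaged by copper. The picolinic acid, K3PO4 and DMSO combination is one used for ortho-disubstituted aryl iodides, and the flanking ether oxygens can assist by coordinating copper.

Step 8
Reactants: 19 1,5-dimethoxy-2-[3,5-dimethoxy-4-(3,4,5-trimethoxyphenoxy)phenoxy]-3-(2,4,6-trimethoxyphenoxy)benzene
Product: 20 5-{2,6-dihydroxy-4-[2,4-dihydroxy-6-(2,4,6-trihydroxyphenoxy)phenoxy]phenoxy}benzene-1,2,3-triol (CNP0018314.0)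
Conditions: BBr3 (20 equiv), CH2Cl2, −78 °C to rt; then degassed H2O, 0 °C, argon
Reagents that add atoms: none
Why: Lewis-acid ether cleavage: BBr3 coordinates each methoxy oxygen and bromide attacks the methyl carbon (SN2), so only alkyl–oxygen bonds break and the three diaryl ether bonds, whose carbons cannot undergo SN2, should survive. Degassed work-up under argon limits oxidation of the pyrogallol ring.

**Compound list**

1 | 3,5-dimethoxyphenol | COc1cc(O)cc(OC)c1 | starting material
2 | 3,5-dimethoxyphenyl N-(propan-2-yl)carbamate | CC(C)NC(=O)Oc1cc(OC)cc(OC)c1 | intermediate
3 | 3,5-dimethoxyphenyl N-(tert-butyldimethylsilyl)-N-(propan-2-yl)carbamate | CC(C)N(C(=O)Oc1cc(OC)cc(OC)c1)[Si](C)(C)C(C)(C)C | intermediate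
4 | [2-({[tert-butyl(dimethyl)silyl](propan-2-yl)carbamoyl}oxy)-4,6-dimethoxyphenyl]lithium | CC(C)N(C(=O)Oc1cc(OC)cc(OC)c1[Li])[Si](C)(C)C(C)(C)C | intermediate
5 | 3,5-dimethoxy-2-(trimethylsilyl)phenyl N-(tert-butyldimethylsilyl)-N-(propan-2-yl)carbamate | CC(C)N(C(=O)Oc1cc(OC)cc(OC)c1[Si](C)(C)C)[Si](C)(C)C(C)(C)C | intermediate
6 | 3,5-dimethoxy-2-(trimethylsilyl)phenyl N-(propan-2-yl)carbamate | CC(C)NC(=O)Oc1cc(OC)cc(OC)c1[Si](C)(C)C | intermediate
7 | 3,5-dimethoxy-2-(trimethylsilyl)phenol | COc1cc(O)c([Si](C)(C)C)c(OC)c1 | intermediate
8 | 3,5-dimethoxy-2-(trimethylsilyl)phenyl trifluoromethanesulfonate | COc1cc(OC)c([Si](C)(C)C)c(OS(=O)(=O)C(F)(F)F)c1 | intermediate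
9 | 2,4,6-trimethoxyphenol | COc1cc(OC)c(O)c(OC)c1 | starting material
10 | potassium 2,4,6-trimethoxyphenoxide | COc1cc(OC)c([O-])c(OC)c1.[K+] | intermediate
11 | 3,5-dimethoxybenzyne | COC1=CC(OC)=CC#C1 | intermediate
12 | [2,4-dimethoxy-6-(2,4,6-trimethoxyphenoxy)phenyl]potassium | COc1cc(OC)c([K])c(Oc2c(OC)cc(OC)cc2OC)c1 | intermediate
13 | 2-iodo-1,5-dimethoxy-3-(2,4,6-trimethoxyphenoxy)benzene | COc1cc(OC)c(I)c(Oc2c(OC)cc(OC)cc2OC)c1 | intermediate
14 | 4-bromo-3,5-dimethoxybenzaldehyde | COc1cc(C=O)cc(OC)c1Br | starting material
15 | 3,4,5-trimethoxyphenol | COc1cc(O)cc(OC)c1OC | starting material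
16 | 3,5-dimethoxy-4-(3,4,5-trimethoxyphenoxy)benzaldehyde | COc1cc(C=O)cc(OC)c1Oc1cc(OC)c(OC)c(OC)c1 | intermediate
17 | 3,5-dimethoxy-4-(3,4,5-trimethoxyphenoxy)phenyl formate | COc1cc(OC=O)cc(OC)c1Oc1cc(OC)c(OC)c(OC)c1 | intermediate
18 | 3,5-dimethoxy-4-(3,4,5-trimethoxyphenoxy)phenol | COc1cc(O)cc(OC)c1Oc1cc(OC)c(OC)c(OC)c1 | intermediate
19 | 1,5-dimethoxy-2-[3,5-dimethoxy-4-(3,4,5-trimethoxyphenoxy)phenoxy]-3-(2,4,6-trimethoxyphenoxy)benzene | COc1cc(OC)c(Oc2cc(OC)cc(OC)c2Oc2cc(OC)c(Oc3cc(OC)c(OC)c(OC)c3)c(OC)c2)c(OC)c1 | intermediate
20 | 5-{2,6-dihydroxy-4-[2,4-dihydroxy-6-(2,4,6-trihydroxyphenoxy)phenoxy]phenoxy}benzene-1,2,3-triol | Oc1cc(O)c(Oc2cc(O)cc(O)c2Oc2cc(O)c(Oc3cc(O)c(O)c(O)c3)c(O)c2)c(O)c1 | target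

**Step count and risk**

Total step count: 8. Longest linear sequence: 6 steps (steps 1, 2, 3, 4, 7 and 8, from 3,5-dimethoxyphenol 1); steps 5 and 6 form the convergent branch.

Least certain steps:

Step 4 (key step, proposed new method). The most likely failure is protonation of the aryl anion 12 before iodine transfer, which would give the iodine-free diaryl ether. Next most likely are electron transfer from the very electron-rich phenoxide 10 to the perfluoroalkyl iodide and addition of 12 to a second aryne. Fallback with known chemistry, setting out from 9 and rejoining at 13: purchased 1-iodo-3,5-dimethoxybenzene (COc1cc(I)cc(OC)c1) would be brominated with NBS in MeCN at 0 °C. By analogy with other 5-substituted resorcinol dimethyl ethers this should go ortho to the halogen and para to a methoxy group, giving 2-bromo-1-iodo-3,5-dimethoxybenzene F1. CuI, picolinic acid and K3PO4 in DMSO at 80 °C should couple 9 at the C–I bond only and give 2-bromo-1,5-dimethoxy-3-(2,4,6-trimethoxyphenoxy)benzene F2. Bromine–lithium exchange (n-BuLi, THF, −78 °C) and quenching with I2 would give 13.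

Step 7. The doubly ortho-oxygenated, electron-rich C–I bond may be engaged only slowly by copper, so that hydrodeiodination of 13 and oxidative degradation of the phenoxide of 18 take over at the temperature required. Fallback, setting out from 13 and 18 and rejoining at 19: the roles of the partners would be exchanged. Iodine–lithium exchange on 13 (n-BuLi, THF, −78 °C), borylation with B(OMe)3 and oxidation (H2O2, NaOH) would give 2,4-dimethoxy-6-(2,4,6-trimethoxyphenoxy)phenol F3. Phenol 18 would be converted with Tf2O and pyridine into 3,5-dimethoxy-4-(3,4,5-trimethoxyphenoxy)phenyl trifluoromethanesulfonate F4. Pd(OAc)2 with the bulky biaryl phosphine t-BuXPhos and K3PO4 in toluene at 100 °C would then join the hindered phenol F3 to the unhindered triflate F4 to give 19.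

Step 8. Cleavage of ten methyl ethers may stop short, and the free decaphenol may be lost through oxidation during aqueous work-up and chromatography. Fallback, setting out from 19 and rejoining at 20: after the BBr3 treatment the crude material would not be isolated as the free phenol but acetylated directly (Ac2O, pyridine) to the deca-O-acetate of 20 F5. This is stable to air and silica and can be separated from partly methylated material. Deacetylation with K2CO3 in degassed MeOH at 0 °C, followed by an acidic resin, would release 20.

Step 5. Coupling at a bromide flanked by two methoxy groups may be sluggish, and the aldehyde may suffer base-mediated side reactions on prolonged heating. Fallback, setting out from 15 and rejoining at 16: purchased 4-fluoro-3,5-dimethoxybenzaldehyde (COc1cc(C=O)cc(OC)c1F) would be treated with 15 and K2CO3 in DMF at 110 °C. This replaces copper catalysis by an uncatalysed addition–elimination para to the formyl group and makes no new intermediate.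

**Further compounds**

F1 | step 4 | 2-bromo-1-iodo-3,5-dimethoxybenzene | COc1cc(I)c(Br)c(OC)c1
F2 | step 4 | 2-bromo-1,5-dimethoxy-3-(2,4,6-trimethoxyphenoxy)benzene | COc1cc(OC)c(Br)c(Oc2c(OC)cc(OC)cc2OC)c1
F3 | step 7 | 2,4-dimethoxy-6-(2,4,6-trimethoxyphenoxy)phenol | COc1cc(OC)c(O)c(Oc2c(OC)cc(OC)cc2OC)c1
F4 | step 7 | 3,5-dimethoxy-4-(3,4,5-trimethoxyphenoxy)phenyl trifluoromethanesulfonate | COc1cc(OS(=O)(=O)C(F)(F)F)cc(OC)c1Oc1cc(OC)c(OC)c(OC)c1
F5 | step 8 | deca-O-acetate of 20 | CC(=O)Oc1cc(OC(C)=O)c(Oc2cc(OC(C)=O)cc(OC(C)=O)c2Oc2cc(OC(C)=O)c(Oc3cc(OC(C)=O)c(OC(C)=O)c(OC(C)=O)c3)c(OC(C)=O)c2)c(OC(C)=O)c1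
F0 | step 5 | none | none
A1 | alternative 1 | dimethyl 2,4,6-trihydroxy-5-{2-[3,5-dimethoxy-4-(3,4,5-trimethoxyphenoxy)phenoxy]-3,5-dimethoxyphenoxy}isophthalate | COC(=O)c1c(O)c(C(=O)OC)c(O)c(Oc2cc(OC)cc(OC)c2Oc2cc(OC)c(Oc3cc(OC)c(OC)c(OC)c3)c(OC)c2)c1O
A2 | alternative 1 | dimethyl 3-oxopentanedioate | COC(=O)CC(=O)CC(=O)OC
A3 | alternative 1 | dimethyl 2-{2-[3,5-dimethoxy-4-(3,4,5-trimethoxyphenoxy)phenoxy]-3,5-dimethoxyphenoxy}propanedioate | COC(=O)C(Oc1cc(OC)cc(OC)c1Oc1cc(OC)c(Oc2cc(OC)c(OC)c(OC)c2)c(OC)c1)C(=O)OC
A4 | alternative 1 | 2-[3,5-dimethoxy-4-(3,4,5-trimethoxyphenoxy)phenoxy]-3,5-dimethoxyphenol | COc1cc(O)c(Oc2cc(OC)c(Oc3cc(OC)c(OC)c(OC)c3)c(OC)c2)c(OC)c1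
A5 | alternative 2 | 3,5-dimethoxy-4-(3,4,5-trimethoxyphenoxy)phenol | COc1cc(O)cc(OC)c1Oc1cc(OC)c(OC)c(OC)c1
A6 | alternative 2 | 4-diazo-3,5-dimethoxycyclohexa-2,5-dien-1-one | COC1=CC(=O)C=C(OC)C1=[N+]=[N-]
A7 | alternative 3 | 4-fluoro-3-methoxy-5-(2,4,6-trimethoxyphenoxy)benzaldehyde | COc1cc(C=O)cc(Oc2c(OC)cc(OC)cc2OC)c1F
A8 | alternative 3 | 4-[3,5-dimethoxy-4-(3,4,5-trimethoxyphenoxy)phenoxy]-3-methoxy-5-(2,4,6-trimethoxyphenoxy)benzaldehyde | COc1cc(OC)c(Oc2cc(C=O)cc(OC)c2Oc2cc(OC)c(Oc3cc(OC)c(OC)c(OC)c3)c(OC)c2)c(OC)c1
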